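## Structural features

The target is a (2S)-flavanone: ring A (benzene) and ring C (dihydropyranone) share the C4a–C8a bond, and the phenyl ring B sits on C2. Ring A is a fully substituted phloroglucinol. It carries O1 on C8a, free hydroxyls on C5 and C7, the C4 ketone on C4a, a 3-methylbut-2-enoyl group on C8, and on C6 a methylene bridge to C3 of a 6-ethyl-4-hydroxy-5-methyl-2H-pyran-2-one. C2 is the only stereocentre and has no stereogenic neighbour. It is benzylic, bears the ring oxygen and lies β to the C4 carbonyl, so it can be lost by retro-oxa-Michael opening of ring C under base or by benzylic ionisation under strong acid. The enone on C8 stands next to the 7-hydroxyl and can close by oxa-Michael addition to a 2,2-dimethylchromanone under acid or base. The methylene bridge between two enolic rings and the acidic pyranone enol are further sensitive points. The real difficulty is regiochemical: three different carbon substituents (at C4a, C6, C8) and one etherified oxygen must be placed around one ring, and once ring A carries two acyl groups it no longer accepts an electrophilic acylation. The key step exploits the fact that O1 (on C8a) is para to C6 and that C6 bears a one-carbon substituent. A phloroglucinaldehyde etherified at its para oxygen has two equivalent ortho carbons, so closing C4–C4a at either gives one chromanone with the formyl group at C6 and leaves C8 as the only unsubstituted ring carbon.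

## Logic of the disconnections

17 is cut between the bridge methylene and C3 of the lactone ring, giving 11 and 15. The bridge carbon becomes the formyl carbon of 11. This makes the route convergent and brings in the acidic lactone last. The forward step must be a near-neutral reductive condensation in which hydride reduces only the condensation intermediate 16, not the enone or the ketones.

11 is traced back to 10 by cutting the two O–benzyl bonds. The phenols must be masked while ring A is acylated and coupled. In 10 each benzyloxy group lies between two carbonyl groups, so chelation-assisted cleavage at low temperature is possible. The forward step must spare the alkene (no hydrogenation) and the O1–C2 ether.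

10 is cut at both bonds of the C8 carbonyl carbon (C8–CO and CO–CH), leading to 9, a one-carbon carbonyl source and a 2-methylpropenyl metal reagent. Ring A of 8 already bears two acyl groups, and acidic acylation conditions would also cyclise the enone. A neutral carbonylative cross-coupling avoids both problems. It must insert the carbonyl faster than it couples directly, and it must run without base so that ring C stays closed.

9 is cut at C8–I to give 8. C8 is the only ring carbon with a hydrogen, and every substituent directs to it, so no regiochemical question arises.

8 is cut at C4–C4a, opening ring C to 6 (key step). The two candidate ring carbons of 6 are equivalent by symmetry, so one bond closes the ring and fixes C4a, C6 and C8 at once. The forward step needs an arene that is still nucleophilic despite the formyl group, which is why the phenols are ethers and not free. It also needs activation that does not ionise the C2–O bond.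

6 is traced back through 4 to 3 by ester cleavage and benzylation. The acid must be freed without forming the ester enolate, which would expel the aryloxide. The benzyl groups are put on after the ether bond because only the para hydroxyl of 1 is free of hydrogen bonding, which is the selectivity the next cut relies on.

3 is cut at O1–C2 to give 1 and 2. The stereocentre is bought and installed by inversion. The forward step demands clean SN2 displacement, reaction at the para oxygen only, and no elimination to a cinnamate.

15 is cut at C4–C5 and O1–C2 of the lactone ring, giving 13 and a malonyl unit; 13 comes from 12. The ketone supplies C5, C6, both alkyl groups and the ring oxygen.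

## Other disconnections considered

Alternative 1: The cut is the C7–C8 bond of ring A, so that the benzene ring is unfolded into a second 4-hydroxy-2-pyranone carrying a 4-methyl-2-oxopent-3-enyl chain; the precursor is the methylene-linked bis-pyranone A1. In the forward key step a magnesium alkoxide would open the chain-bearing lactone to a chelated triketo ester. The chain methylene would then attack the former lactone carbonyl (Claisen condensation) and aromatise to the acylphloroglucinol A2.
- In its favour: the relative position of the C6 bridge and the C8 acyl group is fixed by connectivity before ring A exists. No arene has to be acylated, and no protecting group, palladium, tin or carbon monoxide is needed. On these points it is better than the chosen plan.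
- Against it: A2 has neither ring C nor C2. The phenyl-bearing three-carbon unit must still be attached at the last free ring carbon, which has two different hydroxyl neighbours, so closure through the wrong oxygen would give the 6-acyl-8-alkyl isomer. C2 would have to come from an enantioselective oxa-Michael closure of a system that equilibrates easily. In A2 the enone is flanked by two free hydroxyls in a basic medium, which invites chromanone formation, and the alkoxide must choose between two similar lactones.
- Comparison: structurally, the chosen plan fixes O1, C4a and C6 by symmetry and C8 by default, whereas this one fixes C6 and C8 but leaves O1 open. Mechanistically, the anionic Claisen closure threatens no stereocentre only because none exists yet. In step count, building A1 and then ring C would not be shorter; equal at best.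

Alternative 2: The cut is at both bonds of the C8 carbonyl carbon on a flavanone whose C6 is still unsubstituted. In the forward key step the iodide A3, carbon monoxide and a 2-methylpropenylboron reagent would couple under palladium catalysis with base to give A4.
- In its favour: ring C and C2 are present from the start. The enone is made without acid. The boron reagent is easier to handle and remove than the tin reagent of step 6, which is a point on which it is better. The bond construction is of the same kind as step 6 of the chosen plan, so the two are equal in mechanism there. The sequence could be two or three steps shorter, so it is better on step count.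
- Against it: A3 requires iodination at C8 while C6 is also free and similarly activated, so the regiochemistry is not secured by structure. The base needed for the boron reagent, at elevated temperature, can open ring C by elimination of the aryloxide. The methylene–pyranone unit must be added last to a ring A bearing two acyl groups, after acidic removal of the acetal groups has placed a free 7-hydroxyl next to the enone.
- Comparison: the chosen plan pays for its extra steps with a C6 handle that blocks C6 during iodination and later becomes the bridge. This alternative is shorter but relies on two selectivities that the substrate does not enforce.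

Alternative 3: The cut is the C3–C4 bond of ring C. In the forward key step a carbene catalyst would turn the aldehyde of A5 into an acyl anion equivalent, which displaces the primary tosylate intramolecularly (6-exo-tet) to give A6.
- In its favour: no electrophilic aromatic substitution is involved, so ring A need not be electron-rich. No acid is present, so the benzylic C2–O bond cannot ionise. The reaction is catalytic and occurs one atom away from the stereocentre. On safety for C2 during ring closure it is better than the chosen key step.
- Against it: A6 has both C6 and C8 unsubstituted, so two successive C-functionalisations of ring A would have to be regioselective with no structural bias. A5 requires etherification of a hydrogen-bonded ortho hydroxyl rather than the naturally favoured para one, which costs protection steps. Base can eliminate the tosylate to an enol ether.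
- Comparison: the ring closure itself is milder than the chosen one, but it moves the whole regiochemical problem to the end, where the chosen plan has already solved it. In step count it is longer.

Key step: step 4

Remark on the chemistry: flavanone numbering is used throughout. The two hydroxyls ortho to the formyl group are carried through the ring closure as benzyl ethers, because free phenols would be trifluoroacetylated by the activating anhydride and would then no longer support acylation of a ring that already bears a formyl group. The C8 acyl group is introduced by carbonylative coupling of the C8 iodide, because ring A then carries two acyl groups and acidic acylation would also close the enone onto the 7-oxygen. Compound 2 is (R); inversion gives (S), which is kept through to 17.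

## Route

Step 1
Reactants: 1 2,4,6-trihydroxybenzaldehyde; 2 ethyl (R)-3-hydroxy-3-phenylpropanoate
Product: 3 ethyl (S)-3-(4-formyl-3,5-dihydroxyphenoxy)-3-phenylpropanoate
Conditions: PPh3, DIAD, toluene–THF, −10 °C → rt (1 in slight excess)
Reagents that add atoms: none
Why: Mitsunobu etherification; the para hydroxyl of 1 is the most acidic and the only one not hydrogen-bonded to the formyl group, so it protonates the betaine and attacks the alkoxyphosphonium ion. SN2 displacement inverts the carbinol carbon of 2 and sets C2 as (S); the β-ester group disfavours a benzylic cation.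

Step 2
Reactants: 3 ethyl (S)-3-(4-formyl-3,5-dihydroxyphenoxy)-3-phenylpropanoate
Product: 4 ethyl (S)-3-[3,5-bis(benzyloxy)-4-formylphenoxy]-3-phenylpropanoate
Conditions: BnBr, K2CO3, DMF, rt → 40 °C
Reagents that add atoms: benzyl bromide, BrCc1ccccc1
Why: Williamson etherification of the two chelated phenols; benzyl ethers keep the ring electron-rich, resist the anhydride of step 4 and can later be removed at low temperature without hydrogenation. The mild carbonate base limits E1cB loss of the aryloxide from the β-aryloxy ester.

Step 3
Reactants: 4 ethyl (S)-3-[3,5-bis(benzyloxy)-4-formylphenoxy]-3-phenylpropanoate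
Product: 6 (S)-3-[3,5-bis(benzyloxy)-4-formylphenoxy]-3-phenylpropanoic acid, via trimethylstannyl ester 5 (not isolated)
Conditions: Me3SnOH, ClCH2CH2Cl, 70 °C; then 1 M HCl wash
Reagents that add atoms: trimethyltin hydroxide, C[Sn](C)(C)O
Why: Me3SnOH-mediated ester hydrolysis runs through a tin carboxylate under nearly neutral conditions. This avoids the ester enolate and hence the retro-oxa-Michael loss of the para-formylphenoxide that aqueous hydroxide would risk; C2 is not touched.

Step 4
Reactants: 6 (S)-3-[3,5-bis(benzyloxy)-4-formylphenoxy]-3-phenylpropanoic acid
Product: 8 (S)-5,7-bis(benzyloxy)-6-formylflavanone, via mixed trifluoroacetic anhydride 7 (not isolated)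
Conditions: TFAA, CH2Cl2, 0 °C → rt; aq. NaHCO3 work-up
Reagents that add atoms: none
Why: TFAA converts the carboxyl of 6 into the mixed anhydride 7, an acylium equivalent that is attacked by the ring carbon ortho to the ether oxygen; the arenium ion loses a proton to give the aryl ketone, forming C4–C4a. The closest known reaction type is the intramolecular Friedel–Crafts cycloacylation of 3-aryloxypropanoic acids to chroman-4-ones. Ring C closes as a six-membered ring in the 6-exo-trig mode, the activated carbonyl staying exocyclic. No stereocentre is formed; C2 lies two atoms from the new bond and is kept as long as the benzylic C–O bond does not ionise. Low temperature and a non-nucleophilic medium guard against this, as do the weakly basic aryloxy oxygen (conjugated to the para formyl group) and the β-carbonyl, which destabilises a C2 cation. Regioselectivity is secured by symmetry: the two ortho carbons are equivalent, and each is ortho to the ether oxygen, ortho to one benzyloxy group, para to the other and meta to the formyl group. The benzyl ethers keep the ring nucleophilic where free phenols would be trifluoroacetylated, and the non-enolisable formyl group is inert to the anhydride.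

Step 5
Reactants: 8 (S)-5,7-bis(benzyloxy)-6-formylflavanone
Product: 9 (S)-5,7-bis(benzyloxy)-6-formyl-8-iodoflavanone
Conditions: NIS, TFA (cat.), MeCN, 0 °C → rt, dark
Reagents that add atoms: N-iodosuccinimide, O=C1CCC(=O)N1I
Why: electrophilic aromatic iodination; C8 is the only ring A carbon bearing hydrogen, ortho to O1 and the 7-benzyloxy group, para to the 5-benzyloxy group and meta to both carbonyl-bearing carbons, so all directing effects agree. The unactivated phenyl rings should not compete.

Step 6
Reactants: 9 (S)-5,7-bis(benzyloxy)-6-formyl-8-iodoflavanone
Product: 10 (S)-5,7-bis(benzyloxy)-6-formyl-8-(3-methylbut-2-enoyl)flavanone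
Conditions: CO (3 atm), Bu3SnCH=CMe2, Pd2(dba)3 (cat.), AsPh3, toluene, 80 °C
Reagents that add atoms: carbon monoxide, [C-]#[O+]; tributyl(2-methylprop-1-en-1-yl)stannane, CCCC[Sn](CCCC)(CCCC)C=C(C)C
Why: carbonylative Stille coupling; zerovalent palladium inserts into the C8–I bond, CO insertion gives the acylpalladium species, and transmetalation from the alkenylstannane followed by reductive elimination gives the aryl alkenyl ketone. The two ortho substituents retard direct coupling and so favour insertion. With no base or acid present ring C should stay closed, and the 7-O-benzyl group prevents oxa-Michael closure onto the new enone.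

Step 7
Reactants: 10 (S)-5,7-bis(benzyloxy)-6-formyl-8-(3-methylbut-2-enoyl)flavanone
Product: 11 (S)-6-formyl-5,7-dihydroxy-8-(3-methylbut-2-enoyl)flavanone
Conditions: BCl3, C6HMe5, CH2Cl2, −78 °C; then cold H2O
Reagents that add atoms: none
Why: chelation-assisted Lewis-acid debenzylation; each benzyloxy group lies between two carbonyl groups, BCl3 binds there and releases a benzyl cation that pentamethylbenzene traps by Friedel–Crafts alkylation. At −78 °C the alkene, the formyl group and the cyclic benzylic ether should survive, and the phenol oxygens stay bound to boron until the quench.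

Step 8
Reactants: 12 pentan-3-one
Product: 13 trimethyl(pent-2-en-3-yloxy)silane (E/Z mixture)
Conditions: TMSOTf, Et3N, CH2Cl2, 0 °C
Reagents that add atoms: trimethylsilyl trifluoromethanesulfonate, C[Si](C)(C)OS(=O)(=O)C(F)(F)F
Why: soft enolisation and O-silylation of a symmetrical ketone gives the silyl enol ether; regiochemistry is not an issue and the alkene geometry is irrelevant to the next step.

Step 9
Reactants: 13 trimethyl(pent-2-en-3-yloxy)silane
Product: 15 6-ethyl-4-hydroxy-5-methyl-2H-pyran-2-one, via 4-methyl-3,5-dioxoheptanoyl chloride 14 (not isolated)
Conditions: ClCOCH2COCl, Et2O, −78 °C → rt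
Reagents that add atoms: malonyl dichloride, O=C(Cl)CC(=O)Cl
Why: C-acylation of the silyl enol ether by malonyl dichloride gives 14, whose enol oxygen closes onto the acid chloride (6-exo-trig lactonisation) and tautomerises to the 4-hydroxy-2-pyranone. This is a known route to 5,6-disubstituted 4-hydroxy-2-pyranones from ketone silyl enol ethers.

Step 10
Reactants: 11 (S)-6-formyl-5,7-dihydroxy-8-(3-methylbut-2-enoyl)flavanone; 15 6-ethyl-4-hydroxy-5-methyl-2H-pyran-2-one
Product: 17 (S)-6-[(6-ethyl-4-hydroxy-5-methyl-2-oxo-2H-pyran-3-yl)methyl]-5,7-dihydroxy-8-(3-methylbut-2-enoyl)flavanone, via arylidene pyrandione 16 (not isolated)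
Conditions: Hantzsch ester, L-proline (20 mol %), CH2Cl2–EtOH, rt
Reagents that add atoms: none
Why: organocatalytic three-component reductive alkylation (Knoevenagel condensation followed by Hantzsch ester transfer hydrogenation), known for 4-hydroxycoumarins and 4-hydroxy-2-pyranones with aryl aldehydes. C3 of 15 condenses with the formyl group to 16, an ortho-quinone-methide-like acceptor that takes hydride at the benzylic carbon. The β,β-disubstituted enone and the ketones are not electrophilic enough for the dihydropyridine, and the near-neutral medium should spare C2 and the 7-hydroxyl/enone pair.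

## Compound list

1 | 2,4,6-trihydroxybenzaldehyde | O=Cc1c(O)cc(O)cc1O | starting material
2 | ethyl (R)-3-hydroxy-3-phenylpropanoate | CCOC(=O)C[C@@H](O)c1ccccc1 | starting material
3 | ethyl (S)-3-(4-formyl-3,5-dihydroxyphenoxy)-3-phenylpropanoate | CCOC(=O)C[C@@H](c1ccccc1)Oc1cc(O)c(C=O)c(O)c1 | intermediate
4 | ethyl (S)-3-[3,5-bis(benzyloxy)-4-formylphenoxy]-3-phenylpropanoate | CCOC(=O)C[C@@H](c1ccccc1)Oc1cc(OCc2ccccc2)c(C=O)c(OCc2ccccc2)c1 | intermediate
5 | trimethylstannyl (S)-3-[3,5-bis(benzyloxy)-4-formylphenoxy]-3-phenylpropanoate (not isolated) | C[Sn](C)(C)OC(=O)C[C@@H](c1ccccc1)Oc1cc(OCc2ccccc2)c(C=O)c(OCc2ccccc2)c1 | intermediate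
6 | (S)-3-[3,5-bis(benzyloxy)-4-formylphenoxy]-3-phenylpropanoic acid | OC(=O)C[C@@H](c1ccccc1)Oc1cc(OCc2ccccc2)c(C=O)c(OCc2ccccc2)c1 | intermediate
7 | (S)-3-[3,5-bis(benzyloxy)-4-formylphenoxy]-3-phenylpropanoic trifluoroacetic anhydride (not isolated) | O=C(OC(=O)C(F)(F)F)C[C@@H](c1ccccc1)Oc1cc(OCc2ccccc2)c(C=O)c(OCc2ccccc2)c1 | intermediate
8 | (S)-5,7-bis(benzyloxy)-6-formylflavanone, i.e. (2S)-5,7-bis(benzyloxy)-4-oxo-2-phenyl-3,4-dihydro-2H-chromene-6-carbaldehyde | O=Cc1c(OCc2ccccc2)cc2c(c1OCc1ccccc1)C(=O)C[C@@H](c1ccccc1)O2 | intermediate
9 | (S)-5,7-bis(benzyloxy)-6-formyl-8-iodoflavanone | O=Cc1c(OCc2ccccc2)c(I)c2c(c1OCc1ccccc1)C(=O)C[C@@H](c1ccccc1)O2 | intermediate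
10 | (S)-5,7-bis(benzyloxy)-6-formyl-8-(3-methylbut-2-enoyl)flavanone | O=Cc1c(OCc2ccccc2)c(C(=O)C=C(C)C)c2c(c1OCc1ccccc1)C(=O)C[C@@H](c1ccccc1)O2 | intermediate
11 | (S)-6-formyl-5,7-dihydroxy-8-(3-methylbut-2-enoyl)flavanone | O=Cc1c(O)c(C(=O)C=C(C)C)c2c(c1O)C(=O)C[C@@H](c1ccccc1)O2 | intermediate
12 | pentan-3-one | CCC(=O)CC | starting material
13 | trimethyl(pent-2-en-3-yloxy)silane (E/Z mixture) | CC=C(CC)O[Si](C)(C)C | intermediate
14 | 4-methyl-3,5-dioxoheptanoyl chloride (racemic, enolisable; not isolated) | CCC(=O)C(C)C(=O)CC(=O)Cl | intermediate
15 | 6-ethyl-4-hydroxy-5-methyl-2H-pyran-2-one | CCc1oc(=O)cc(O)c1C | intermediate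
16 | (S)-6-[(6-ethyl-5-methyl-2,4-dioxo-2H-pyran-3(4H)-ylidene)methyl]-5,7-dihydroxy-8-(3-methylbut-2-enoyl)flavanone (alkene geometry not defined; not isolated) | CCC1=C(C)C(=O)C(=Cc2c(O)c(C(=O)C=C(C)C)c3c(c2O)C(=O)C[C@@H](c2ccccc2)O3)C(=O)O1 | intermediate
17 | (S)-6-[(6-ethyl-4-hydroxy-5-methyl-2-oxo-2H-pyran-3-yl)methyl]-5,7-dihydroxy-8-(3-methylbut-2-enoyl)flavanone | CCc1oc(=O)c(Cc2c(O)c(C(=O)C=C(C)C)c3c(c2O)C(=O)C[C@@H](c2ccccc2)O3)c(O)c1C | target

## Step count and least certain steps

Total step count: 10. Longest linear sequence: 8 (steps 1–7 and 10); steps 8–9 form the short second branch.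

Step 4 (key step). The most likely failure is ionisation of the benzylic C2–O bond, with loss of the aryloxide and elimination to a cinnamic acid, or re-closure with loss of configuration. This would compete with a sluggish ring acylation, because the formyl group lowers the nucleophilicity of the arene; adding a strong acid co-catalyst to speed the acylation would also speed the ionisation. Fallback: remove the deactivation instead of forcing the electrophile.
- From 4, the formyl group would be masked with propane-1,3-dithiol (BF3·OEt2 cat., CH2Cl2, 0 °C) as ethyl (S)-3-[3,5-bis(benzyloxy)-4-(1,3-dithian-2-yl)phenoxy]-3-phenylpropanoate F1.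
- Me3SnOH cleavage as in step 3 would give (S)-3-[3,5-bis(benzyloxy)-4-(1,3-dithian-2-yl)phenoxy]-3-phenylpropanoic acid F2.
- Its ring, now free of an electron-withdrawing group, should cyclise with TFAA at −20 °C to (S)-5,7-bis(benzyloxy)-6-(1,3-dithian-2-yl)flavanone F3.
- MeI and CaCO3 in aqueous MeCN would unmask the aldehyde and rejoin the route at 8.

Step 1. The activated alcohol may undergo β-elimination to ethyl cinnamate, since the hydrogens α to the ester are acidic. Partial loss of configuration through a benzylic ion pair and alkylation of a second hydroxyl are lesser risks. Fallback: use an alcohol without carbonyl-activated hydrogens.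
- Commercial (R)-1-phenylpropane-1,3-diol would be silylated at the primary hydroxyl (TBSCl, imidazole) to (R)-3-[(tert-butyldimethylsilyl)oxy]-1-phenylpropan-1-ol F4.
- Mitsunobu inversion with 1 would give (S)-4-{3-[(tert-butyldimethylsilyl)oxy]-1-phenylpropoxy}-2,6-dihydroxybenzaldehyde F5.
- Benzylation as in step 2 would give (S)-2,6-bis(benzyloxy)-4-{3-[(tert-butyldimethylsilyl)oxy]-1-phenylpropoxy}benzaldehyde F6.
- HF·pyridine would release (S)-2,6-bis(benzyloxy)-4-(3-hydroxy-1-phenylpropoxy)benzaldehyde F7.
- TEMPO with PhI(OAc)2 in aqueous MeCN would oxidise the primary alcohol to the acid and rejoin the route at 6.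

Step 6. At the doubly ortho-substituted C8, transmetalation may be slow, so protodehalogenation or direct coupling without carbon monoxide uptake may compete. Fallback without carbon monoxide or tin:
- From 9, Sonogashira coupling with 2-methylbut-3-yn-2-ol (PdCl2(PPh3)2, CuI, Et3N, THF, rt) would give (S)-5,7-bis(benzyloxy)-6-formyl-8-(3-hydroxy-3-methylbut-1-yn-1-yl)flavanone F8.
- Meyer–Schuster rearrangement of this tertiary propargylic alcohol (Ph3PAuNTf2 cat., MeOH, toluene, rt) would give the enone and rejoin the route at 10.

Step 7. The Lewis acid may cleave the O1–C2 benzylic ether, which is now ortho to the C8 carbonyl, opening ring C with loss of configuration. Hydrogen chloride may also add to the enone, or the enone may close onto the freed 7-oxygen during the quench. Fallback: deprotect before the enone exists.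
- From 9, the same BCl3/C6HMe5 treatment would give (S)-6-formyl-5,7-dihydroxy-8-iodoflavanone F9.
- The base-free carbonylative Stille coupling of step 6 on this iodophenol would rejoin the route at 11.

Step 10. Condensation at the doubly chelated, hindered aldehyde may be incomplete. The amine catalyst may promote oxa-Michael closure of the 7-hydroxyl onto the enone, and a second pyranone may add to 16 before hydride transfer. Fallback: make the bridge by cationic benzylation while the phenols are still protected.
- From 10, chemoselective reduction of the aldehyde (NaBH4, CH2Cl2–EtOH, −78 °C) would give (S)-5,7-bis(benzyloxy)-6-(hydroxymethyl)-8-(3-methylbut-2-enoyl)flavanone F10.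
- Acid-catalysed C3-benzylation of 15 with this electron-rich benzylic alcohol (Sc(OTf)3 cat., MeCN, rt) would give (S)-5,7-bis(benzyloxy)-6-[(6-ethyl-4-hydroxy-5-methyl-2-oxo-2H-pyran-3-yl)methyl]-8-(3-methylbut-2-enoyl)flavanone F11.
- BCl3/C6HMe5 at −78 °C would remove the benzyl groups and rejoin the route at 17.

## Further compounds

F1 | step 4 | ethyl (S)-3-[3,5-bis(benzyloxy)-4-(1,3-dithian-2-yl)phenoxy]-3-phenylpropanoate | CCOC(=O)C[C@@H](c1ccccc1)Oc1cc(OCc2ccccc2)c(C2SCCCS2)c(OCc2ccccc2)c1
F2 | step 4 | (S)-3-[3,5-bis(benzyloxy)-4-(1,3-dithian-2-yl)phenoxy]-3-phenylpropanoic acid | OC(=O)C[C@@H](c1ccccc1)Oc1cc(OCc2ccccc2)c(C2SCCCS2)c(OCc2ccccc2)c1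
F3 | step 4 | (S)-5,7-bis(benzyloxy)-6-(1,3-dithian-2-yl)flavanone | O=C1C[C@@H](c2ccccc2)Oc2cc(OCc3ccccc3)c(C3SCCCS3)c(OCc3ccccc3)c12
F4 | step 1 | (R)-3-[(tert-butyldimethylsilyl)oxy]-1-phenylpropan-1-ol | CC(C)(C)[Si](C)(C)OCC[C@@H](O)c1ccccc1
F5 | step 1 | (S)-4-{3-[(tert-butyldimethylsilyl)oxy]-1-phenylpropoxy}-2,6-dihydroxybenzaldehyde | CC(C)(C)[Si](C)(C)OCC[C@@H](c1ccccc1)Oc1cc(O)c(C=O)c(O)c1
F6 | step 1 | (S)-2,6-bis(benzyloxy)-4-{3-[(tert-butyldimethylsilyl)oxy]-1-phenylpropoxy}benzaldehyde | CC(C)(C)[Si](C)(C)OCC[C@@H](c1ccccc1)Oc1cc(OCc2ccccc2)c(C=O)c(OCc2ccccc2)c1
F7 | step 1 | (S)-2,6-bis(benzyloxy)-4-(3-hydroxy-1-phenylpropoxy)benzaldehyde | OCC[C@@H](c1ccccc1)Oc1cc(OCc2ccccc2)c(C=O)c(OCc2ccccc2)c1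
F8 | step 6 | (S)-5,7-bis(benzyloxy)-6-formyl-8-(3-hydroxy-3-methylbut-1-yn-1-yl)flavanone | O=Cc1c(OCc2ccccc2)c(C#CC(C)(C)O)c2c(c1OCc1ccccc1)C(=O)C[C@@H](c1ccccc1)O2
F9 | step 7 | (S)-6-formyl-5,7-dihydroxy-8-iodoflavanone | O=Cc1c(O)c(I)c2c(c1O)C(=O)C[C@@H](c1ccccc1)O2
F10 | step 10 | (S)-5,7-bis(benzyloxy)-6-(hydroxymethyl)-8-(3-methylbut-2-enoyl)flavanone | OCc1c(OCc2ccccc2)c(C(=O)C=C(C)C)c2c(c1OCc1ccccc1)C(=O)C[C@@H](c1ccccc1)O2
F11 | step 10 | (S)-5,7-bis(benzyloxy)-6-[(6-ethyl-4-hydroxy-5-methyl-2-oxo-2H-pyran-3-yl)methyl]-8-(3-methylbut-2-enoyl)flavanone | CCc1oc(=O)c(Cc2c(OCc3ccccc3)c(C(=O)C=C(C)C)c3c(c2OCc2ccccc2)C(=O)C[C@@H](c2ccccc2)O3)c(O)c1C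
A1 | alternative 1 | 6-ethyl-4-hydroxy-3-{[4-hydroxy-6-(4-methyl-2-oxopent-3-en-1-yl)-2-oxo-2H-pyran-3-yl]methyl}-5-methyl-2H-pyran-2-one | CCc1oc(=O)c(Cc2c(O)cc(CC(=O)C=C(C)C)oc2=O)c(O)c1C
A2 | alternative 1 | 6-ethyl-4-hydroxy-5-methyl-3-{[2,4,6-trihydroxy-3-(3-methylbut-2-enoyl)phenyl]methyl}-2H-pyran-2-one | CCc1oc(=O)c(Cc2c(O)cc(O)c(C(=O)C=C(C)C)c2O)c(O)c1C
A3 | alternative 2 | (S)-8-iodo-5,7-bis(methoxymethoxy)flavanone | O=C1C[C@@H](c2ccccc2)Oc2c(I)c(OCOC)cc(OCOC)c12
A4 | alternative 2 | (S)-5,7-bis(methoxymethoxy)-8-(3-methylbut-2-enoyl)flavanone | O=C1C[C@@H](c2ccccc2)Oc2c(C(=O)C=C(C)C)c(OCOC)cc(OCOC)c12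
A5 | alternative 3 | (R)-2-[5-(benzyloxy)-2-formyl-3-hydroxyphenoxy]-2-phenylethyl 4-methylbenzenesulfonate | Cc1ccc(cc1)S(=O)(=O)OC[C@@H](c1ccccc1)Oc1cc(OCc2ccccc2)cc(O)c1C=O
A6 | alternative 3 | (S)-7-(benzyloxy)-5-hydroxyflavanone | O=C1C[C@@H](c2ccccc2)Oc2cc(OCc3ccccc3)cc(O)c12
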